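## Retrosynthetic overview

1. Target 14 ⇐ penta-O-benzyl ether 13 by neutral global debenzylation (last step).
2. 13 ⇐ ketone 9 + carbinol 11. The Cα–CHAr2 bond and the only stereocentre are made in one catalytic step: a chiral phosphoric acid joins the enol of 9 to the p-quinone methide 12 formed in situ. This replaces the usual aryl-metal conjugate addition to an α-chromonyl chalcone or an auxiliary-controlled alkylation.
3. 9 ⇐ chromone-3-acetic acid 6 + 1,3,5-tris(benzyloxy)benzene 7 (Friedel–Crafts acylation).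
4. 6 ⇐ γ-keto ester 3 + one carbon from DMF-DMA; 3 ⇐ acetophenone 1 + tert-butyl bromoacetate.
5. Rings: all benzene rings are bought. The only ring built is the pyran-4-one of the chromone (step 2), before the stereocentre exists.

Assumption: 1 and 7 are taken as catalogue compounds, and (R)-TRIP is written as the catalyst hand that gives the (R)-ketone in step 6; the sense of induction of this new step must be read from experiment (ECD or rotation of 14 against natural chamaechromone), and (S)-TRIP is used unchanged otherwise if the first run gives the antipode.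

## Route

Step 1
Reactants: 1 1-[2,4-bis(benzyloxy)-6-hydroxyphenyl]ethan-1-one
Product: 3 tert-butyl 4-[2,4-bis(benzyloxy)-6-hydroxyphenyl]-4-oxobutanoate, via dilithium 3,5-bis(benzyloxy)-2-(1-oxidoethenyl)phenolate 2 (not isolated)
Conditions: LiHMDS (2.2 equiv), THF, −78 °C; then BrCH2CO2tBu (1.05 equiv), −78 → −20 °C; aq NH4Cl
Reagents that add atoms: tert-butyl bromoacetate, CC(C)(C)OC(=O)CBr
Why: Enolate alkylation (SN2) of the phenoxide–enolate dianion, whose enolate carbon is far more nucleophilic than the lithium-chelated phenoxide oxygen; no stereocentre is formed.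

Step 2
Reactants: 3 tert-butyl 4-[2,4-bis(benzyloxy)-6-hydroxyphenyl]-4-oxobutanoate
Product: 5 tert-butyl 2-[5,7-bis(benzyloxy)-4-oxo-4H-chromen-3-yl]acetate, via tert-butyl (3E)-3-[2,4-bis(benzyloxy)-6-hydroxybenzoyl]-4-(dimethylamino)but-3-enoate 4 (not isolated)
Conditions: DMF-DMA (1.5 equiv), PhMe, 100 °C; then AcOH, 60 °C
Reagents that add atoms: N,N-dimethylformamide dimethyl acetal, COC(OC)N(C)C
Why: Enaminone condensation at the only sufficiently acidic CH2 (α to the ketone), then intramolecular addition–elimination by the ortho-OH with loss of Me2NH; this is the chromone annulation used for isoflavones and 3-benzylchromones.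

Step 3
Reactants: 5 tert-butyl 2-[5,7-bis(benzyloxy)-4-oxo-4H-chromen-3-yl]acetate
Product: 6 2-[5,7-bis(benzyloxy)-4-oxo-4H-chromen-3-yl]acetic acid
Conditions: TFA/CH2Cl2 (1:3), 0 °C → rt
Reagents that add atoms: none
Why: Acidolysis (E1) of the tert-butyl ester; the chromone and the aryl benzyl ethers tolerate cold TFA for the short reaction time.

Step 4
Reactants: 6 2-[5,7-bis(benzyloxy)-4-oxo-4H-chromen-3-yl]acetic acid; 7 1,3,5-tris(benzyloxy)benzene
Product: 9 2-[5,7-bis(benzyloxy)-4-oxo-4H-chromen-3-yl]-1-[2,4,6-tris(benzyloxy)phenyl]ethan-1-one, via 2-[5,7-bis(benzyloxy)-4-oxo-4H-chromen-3-yl]acetic trifluoroacetic anhydride 8 (not isolated)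
Conditions: TFAA (1.2 equiv), CH2Cl2, 0 °C, 20 min; then 7 (1.3 equiv), 0 °C → rt
Reagents that add atoms: none
Why: Friedel–Crafts acylation through the acyl trifluoroacetate; the phloroglucinol triether is nucleophilic enough to react without a metal Lewis acid (so the benzyl ethers survive), its C3 symmetry allows one regioisomer only, and the new acyl group stops a second acylation.

Step 5
Reactants: 10 4,4'-dihydroxybenzophenone
Product: 11 bis(4-hydroxyphenyl)methanol
Conditions: NaBH4 (3 equiv), THF/MeOH, 50 °C; aq NH4Cl to pH 7 at 0 °C; used at once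
Reagents that add atoms: none
Why: Hydride reduction of the diaryl ketone; the carbinol is acid-labile (it is the precursor of 12), so it is worked up neutral and not stored.

Step 6
Reactants: 9 2-[5,7-bis(benzyloxy)-4-oxo-4H-chromen-3-yl]-1-[2,4,6-tris(benzyloxy)phenyl]ethan-1-one; 11 bis(4-hydroxyphenyl)methanol
Product: 13 (2R)-2-[5,7-bis(benzyloxy)-4-oxo-4H-chromen-3-yl]-3,3-bis(4-hydroxyphenyl)-1-[2,4,6-tris(benzyloxy)phenyl]propan-1-one, via 4-[(4-hydroxyphenyl)methylidene]cyclohexa-2,5-dien-1-one 12 (not isolated)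
Conditions: (R)-TRIP (10 mol %), 5 Å MS, DCE, 0 → 25 °C; 11 (1.5 equiv) added in portions over 8 h
Reagents that add atoms: none
Why: Proposed new method: the phosphoric acid dehydrates 11 to the p-quinone methide 12 and holds it by a P–OH···O=C hydrogen bond, while its P=O binds the O–H of the chromone-conjugated enol of 9 (the only O–H donor on that partner), so the enol carbon adds 1,6 to the exocyclic CH inside the chiral pocket with one enol face screened by a 2,4,6-triisopropylphenyl wall, and rearomatisation gives the bisphenol and the (R)-centre; the closest known reactions are phosphoric-acid-catalysed enantioselective 1,6-additions to p-quinone methides generated in situ from p-hydroxybenzyl alcohols and phosphoric-acid "enol catalysis" for direct α-functionalisation of α-aryl ketones, and the product should not racemise because its tetrasubstituted enol is strongly disfavoured by A1,3 strain.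

Step 7
Reactants: 13 (2R)-2-[5,7-bis(benzyloxy)-4-oxo-4H-chromen-3-yl]-3,3-bis(4-hydroxyphenyl)-1-[2,4,6-tris(benzyloxy)phenyl]propan-1-one
Product: 14 (2R)-2-(5,7-dihydroxy-4-oxo-4H-chromen-3-yl)-3,3-bis(4-hydroxyphenyl)-1-(2,4,6-trihydroxyphenyl)propan-1-one
Conditions: H2 (1 atm), 10% Pd/C, EtOAc/MeOH (1:1), rt; stopped at full debenzylation
Reagents that add atoms: none
Why: Hydrogenolysis of the five aryl benzyl ethers under neutral conditions leaves the α-stereocentre, the hydrogen-bonded aryl ketone and the 3-substituted chromone untouched.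

## Compound list

1 | 1-[2,4-bis(benzyloxy)-6-hydroxyphenyl]ethan-1-one | CC(=O)c1c(O)cc(OCc2ccccc2)cc1OCc1ccccc1 | starting material
2 | dilithium 3,5-bis(benzyloxy)-2-(1-oxidoethenyl)phenolate | [Li+].[Li+].C=C([O-])c1c([O-])cc(OCc2ccccc2)cc1OCc1ccccc1 | intermediate (not isolated)
3 | tert-butyl 4-[2,4-bis(benzyloxy)-6-hydroxyphenyl]-4-oxobutanoate | CC(C)(C)OC(=O)CCC(=O)c1c(O)cc(OCc2ccccc2)cc1OCc1ccccc1 | intermediate
4 | tert-butyl (3E)-3-[2,4-bis(benzyloxy)-6-hydroxybenzoyl]-4-(dimethylamino)but-3-enoate | CC(C)(C)OC(=O)C/C(=C\N(C)C)C(=O)c1c(O)cc(OCc2ccccc2)cc1OCc1ccccc1 | intermediate (not isolated)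
5 | tert-butyl 2-[5,7-bis(benzyloxy)-4-oxo-4H-chromen-3-yl]acetate | CC(C)(C)OC(=O)Cc1coc2cc(OCc3ccccc3)cc(OCc3ccccc3)c2c1=O | intermediate
6 | 2-[5,7-bis(benzyloxy)-4-oxo-4H-chromen-3-yl]acetic acid | OC(=O)Cc1coc2cc(OCc3ccccc3)cc(OCc3ccccc3)c2c1=O | intermediate
7 | 1,3,5-tris(benzyloxy)benzene | c1ccc(COc2cc(OCc3ccccc3)cc(OCc3ccccc3)c2)cc1 | starting material
8 | 2-[5,7-bis(benzyloxy)-4-oxo-4H-chromen-3-yl]acetic trifluoroacetic anhydride | O=C(Cc1coc2cc(OCc3ccccc3)cc(OCc3ccccc3)c2c1=O)OC(=O)C(F)(F)F | intermediate (not isolated)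
9 | 2-[5,7-bis(benzyloxy)-4-oxo-4H-chromen-3-yl]-1-[2,4,6-tris(benzyloxy)phenyl]ethan-1-one | O=C(Cc1coc2cc(OCc3ccccc3)cc(OCc3ccccc3)c2c1=O)c1c(OCc2ccccc2)cc(OCc2ccccc2)cc1OCc1ccccc1 | intermediate
10 | 4,4'-dihydroxybenzophenone | O=C(c1ccc(O)cc1)c1ccc(O)cc1 | starting material
11 | bis(4-hydroxyphenyl)methanol | OC(c1ccc(O)cc1)c1ccc(O)cc1 | intermediate
12 | 4-[(4-hydroxyphenyl)methylidene]cyclohexa-2,5-dien-1-one | O=C1C=CC(=Cc2ccc(O)cc2)C=C1 | intermediate (not isolated)
13 | (2R)-2-[5,7-bis(benzyloxy)-4-oxo-4H-chromen-3-yl]-3,3-bis(4-hydroxyphenyl)-1-[2,4,6-tris(benzyloxy)phenyl]propan-1-one | O=C(c1c(OCc2ccccc2)cc(OCc2ccccc2)cc1OCc1ccccc1)[C@@H](c1coc2cc(OCc3ccccc3)cc(OCc3ccccc3)c2c1=O)C(c1ccc(O)cc1)c1ccc(O)cc1 | intermediate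
14 | (2R)-2-(5,7-dihydroxy-4-oxo-4H-chromen-3-yl)-3,3-bis(4-hydroxyphenyl)-1-(2,4,6-trihydroxyphenyl)propan-1-one (chamaechromone) | O=C(c1c(O)cc(O)cc1O)[C@@H](c1coc2cc(O)cc(O)c2c1=O)C(c1ccc(O)cc1)c1ccc(O)cc1 | target

## Step count and risks

Total steps: 7. Longest linear sequence: 6 (steps 1, 2, 3, 4, 6, 7); step 5 is a one-step side branch.

Most likely to fail, step 6. The hindered ketone may enolise slowly, 11/12 may self-condense through their phenol rings, the benzyloxy-rich rings of 9 may be C-alkylated, and the ee or its sense may be wrong. The fallback sets out from 9 and comes back at 13. The same partners 9 and 11 are joined with an achiral acid (diphenyl phosphate, DCE, rt) to give racemic 2-[5,7-bis(benzyloxy)-4-oxo-4H-chromen-3-yl]-3,3-bis(4-hydroxyphenyl)-1-[2,4,6-tris(benzyloxy)phenyl]propan-1-one F1. F1 is resolved by preparative SFC on an amylose carbamate phase, and the (R)-enantiomer is 13. Stereocontrol by catalyst is thereby replaced by resolution.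

Second, step 4. The acyl trifluoroacetate of a chromonylacetic acid may self-condense, TFAA may trifluoroacetylate 7, acid may move benzyl groups, and acid may isomerise 9 (a masked 1,4-dicarbonyl) to a furan. The fallback sets out from 1 and comes back at 9, making the CH2–C3 bond instead of the aryl–CO bond. Compound 1 and DMF-DMA give (2E)-1-[2,4-bis(benzyloxy)-6-hydroxyphenyl]-3-(dimethylamino)prop-2-en-1-one F2. Iodine in CHCl3 cyclises F2 to 5,7-bis(benzyloxy)-3-iodo-4H-chromen-4-one F3. Separately, 1 is benzylated (BnBr, K2CO3, DMF, 80 °C) to 1-[2,4,6-tris(benzyloxy)phenyl]ethan-1-one F4. Palladium-catalysed ketone α-arylation of F4 with F3 (Pd2(dba)3, Xantphos, K3PO4, PhMe, 80 °C) then gives 9 without any acylium chemistry.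

Third, step 7. The chromone C2=C3 bond may be saturated, or the two flanking benzyl ethers may come off slowly. The fallback sets out from 9 and comes back at 14, changing the protecting groups before the stereocentre exists. Compound 9 is debenzylated without reduction (BCl3, pentamethylbenzene, CH2Cl2, −78 °C) to 2-(5,7-dihydroxy-4-oxo-4H-chromen-3-yl)-1-(2,4,6-trihydroxyphenyl)ethan-1-one F5. Ac2O/pyridine gives 2-[5,7-bis(acetyloxy)-4-oxo-4H-chromen-3-yl]-1-[2,4,6-tris(acetyloxy)phenyl]ethan-1-one F6, whose acetoxy rings are also much poorer Friedel–Crafts partners. The step 6 conditions with 11 then give (2R)-2-[5,7-bis(acetyloxy)-4-oxo-4H-chromen-3-yl]-3,3-bis(4-hydroxyphenyl)-1-[2,4,6-tris(acetyloxy)phenyl]propan-1-one F7. Neutral solvolysis of the aryl acetates (NH4OAc, MeOH/H2O 4:1, rt) delivers 14.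

## Further compounds

F1 | step 6 | racemic 2-[5,7-bis(benzyloxy)-4-oxo-4H-chromen-3-yl]-3,3-bis(4-hydroxyphenyl)-1-[2,4,6-tris(benzyloxy)phenyl]propan-1-one | O=C(c1c(OCc2ccccc2)cc(OCc2ccccc2)cc1OCc1ccccc1)C(c1coc2cc(OCc3ccccc3)cc(OCc3ccccc3)c2c1=O)C(c1ccc(O)cc1)c1ccc(O)cc1
F2 | step 4 | (2E)-1-[2,4-bis(benzyloxy)-6-hydroxyphenyl]-3-(dimethylamino)prop-2-en-1-one | CN(C)/C=C/C(=O)c1c(O)cc(OCc2ccccc2)cc1OCc1ccccc1
F3 | step 4 | 5,7-bis(benzyloxy)-3-iodo-4H-chromen-4-one | Ic1coc2cc(OCc3ccccc3)cc(OCc3ccccc3)c2c1=O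
F4 | step 4 | 1-[2,4,6-tris(benzyloxy)phenyl]ethan-1-one | CC(=O)c1c(OCc2ccccc2)cc(OCc2ccccc2)cc1OCc1ccccc1
F5 | step 7 | 2-(5,7-dihydroxy-4-oxo-4H-chromen-3-yl)-1-(2,4,6-trihydroxyphenyl)ethan-1-one | O=C(Cc1coc2cc(O)cc(O)c2c1=O)c1c(O)cc(O)cc1O
F6 | step 7 | 2-[5,7-bis(acetyloxy)-4-oxo-4H-chromen-3-yl]-1-[2,4,6-tris(acetyloxy)phenyl]ethan-1-one | CC(=O)Oc1cc(OC(C)=O)c(C(=O)Cc2coc3cc(OC(C)=O)cc(OC(C)=O)c3c2=O)c(OC(C)=O)c1
F7 | step 7 | (2R)-2-[5,7-bis(acetyloxy)-4-oxo-4H-chromen-3-yl]-3,3-bis(4-hydroxyphenyl)-1-[2,4,6-tris(acetyloxy)phenyl]propan-1-one | O=C(c1c(OC(C)=O)cc(OC(C)=O)cc1OC(C)=O)[C@@H](c1coc2cc(OC(C)=O)cc(OC(C)=O)c2c1=O)C(c1ccc(O)cc1)c1ccc(O)cc1
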